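**Slow steps.** I start from slowness: which steps are too slow to count in 15 s?

solid substrate 3.0 M; gas phase 170 mM (held); time 15 s

    2 starting material → homo dimer (k1 = 4.7 × 10⁻⁵ M⁻¹ s⁻¹)
    starting material + dissolved gas → target (k2 = 0.22 M⁻¹ s⁻¹)
    dissolved gas + target → over-reacted product (k3 = 0.057 M⁻¹ s⁻¹)
    solid substrate ⇌ starting material, rate k4*(cs4 - [starting material]) while solid is left; crystals form when [starting material] > cs4 (cs4 = 1.8 M, k4 = 0.14 s⁻¹)
    starting material ⇌ dormant form (K5 = 4.7, k5 = 0.11 s⁻¹)
    gas phase ⇌ dissolved gas, rate k6*(csat - [dissolved gas]) (k6 = 0.66 s⁻¹, csat = 170 mM)

- a species is counted by the solid substrate in it: one homo dimer counts as two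
- for a step with 2 of a species take k times the square, and two of it per event
- given per volume of solution although it is solid: solid substrate
- at the start none of the gas is dissolved
- at the start none of the solid substrate is in solution
- run time (flask): 15 s

* the target standing at 15 s, as a percentage of the solid substrate charged
* concentration of dissolved gas in solution at 15 s, in percent of saturation

**What matters.** The dimer constant can be far off. Even at the solubility, the starting material's half-life by that step is 5910 s, far longer than the run. The over-reaction constant can be rough too: it is about a quarter of the target step's constant, and it needs target, which starts at nothing. I want the solid feed, the drain to the dormant form, the target step and the gas transfer known well, and each of them stands in my reckoning below.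

**Half-gas level.** Gas enters in proportion to its shortfall and is taken in a pseudo-first-order way by the starting material. When the two frequencies are equal, the gas stands at half saturation. That zero of the scale lies at a starting material of 3.00 M, the half-gas level. With over-reaction neglected, the share of saturation is one over one plus starting material divided by this level.

**My reckoning.** I drop the return from the dormant form and take the gas as saturated. Feed then balances losses at 0.877 M, below the half-gas level. So the gas stands at 77.4 %. Target forms at 0.0254 M s⁻¹ after a fill time of 3.48 s, which gives 9.74 %.

**The forecast.** It says 9.7 % and 74 %, on the ground that the “dissolved gas sits at a quasi-steady balance between gas transfer and consumption”. My gas figure is higher.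

**The result.** The flask gives 9.79 % and 74.9 %. At 15.0 s its starting material stands at 31.8 % of the charge, or 0.953 M, and the half-gas level turns that into 75.9 %. In the same recipe read at 40 s, starting material is 11.9 % and target 22.2 %. Target now counts against its own half-gas level of 11.6 M, so I reckon 85.0 %, and the gas there reads 84.8 % of saturation.

The rate constants are those of an exercise; the rest is arithmetic.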